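**Plan**
- Ring A carries Br, H, Br, H on four consecutive carbons (C3–C6) and O-aryl and OH on the adjacent pair C2 and C1. The retrosynthesis reads the C1–OH bond as a C–B bond, then cuts the C1–C6 and C2–C3 bonds, so C3–C6 come from 3,5-dibromo-2-pyrone and C1/C2 from an alkyne bearing boron and the ring B oxygen.
- The aryloxyethynyl boronate is traced back through C–B formation, two HBr eliminations and a Br2 addition to an aryl vinyl ether, and from there to the ring B–C phenol.
- That phenol is cut at its O-methyl bond, at the C–I bond (from C–NO2), at the diaryl ether C–O bond (SNAr) and at the three C–Br bonds of ring B, ending at guaiacol.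
- Forward: ring B is brominated, ring C is attached and iodinated, the ring B oxygen is carried to the alkynylboronate, ring A is built last by cycloaddition with loss of CO2, and the C–B bond is oxidised to the phenol.
- Stereochemistry: the target has no stereocentre. Only regiochemistry has to be controlled, by directing effects in step 1 and by alkyne polarisation in the key step.

Key step: step 11

Remark: tribromination of guaiacol is assumed to stop at the 4,5,6-tribromide, the position ortho to the methoxy group being the least activated.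

**Step 1**
Reactants: 1 guaiacol (2-methoxyphenol)
Product: 4 2,3,4-tribromo-6-methoxyphenol, via 4-bromo-2-methoxyphenol 2 (not isolated), via 2,4-dibromo-6-methoxyphenol 3 (not isolated)
Conditions: Br2 (3.2 equiv), AcOH, rt → 50 °C
Reagents that add atoms: bromine, BrBr
Why: Electrophilic aromatic bromination is directed by the free hydroxyl to its para and ortho positions and by the methoxy group to its para position, so three equivalents of Br2 should fill C4, C6 and C5 of guaiacol and leave the position ortho to the methoxy group untouched.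

**Step 2**
Reactants: 4 2,3,4-tribromo-6-methoxyphenol; 5 4-bromo-1-fluoro-2-nitrobenzene
Product: 6 1,2,3-tribromo-4-(4-bromo-2-nitrophenoxy)-5-methoxybenzene
Conditions: K2CO3, DMF, 90 °C
Reagents that add atoms: none
Why: Nucleophilic aromatic substitution (SNAr), in which the phenoxide of 4 adds to the fluorine-bearing carbon of 5 activated by the ortho nitro group and fluoride leaves from the Meisenheimer adduct, the bromine para to fluorine being unactivated.

**Step 3**
Reactants: 6 1,2,3-tribromo-4-(4-bromo-2-nitrophenoxy)-5-methoxybenzene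
Product: 7 5-bromo-2-(2,3,4-tribromo-6-methoxyphenoxy)aniline
Conditions: Fe powder, AcOH, EtOH, 70 °C
Reagents that add atoms: none
Why: Béchamp-type dissolving-metal reduction converts the nitro group into the amine by electron transfer from iron in acetic acid, conditions that leave aryl bromides and the diaryl ether intact.

**Step 4**
Reactants: 7 5-bromo-2-(2,3,4-tribromo-6-methoxyphenoxy)aniline
Product: 9 1,2,3-tribromo-4-(4-bromo-2-iodophenoxy)-5-methoxybenzene, via diazonium tosylate 8 (not isolated)
Conditions: NaNO2, p-TsOH·H2O, KI, MeCN–H2O, 10 °C → rt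
Reagents that add atoms: potassium iodide, [K+].[I-]
Why: Sandmeyer-type iodination, in which diazotisation of the weakly basic aniline gives a diazonium tosylate that iodide reduces and captures without copper, ring closure onto ring B being blocked because both of its positions ortho to the ether oxygen are substituted.

**Step 5**
Reactants: 9 1,2,3-tribromo-4-(4-bromo-2-iodophenoxy)-5-methoxybenzene
Product: 11 3,4,5-tribromo-2-(4-bromo-2-iodophenoxy)phenol, via aryloxydibromoborane 10 (not isolated)
Conditions: BBr3, CH2Cl2, −78 °C → rt; then H2O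
Reagents that add atoms: none
Why: Lewis-acid ether cleavage, in which BBr3 coordinates the methoxy oxygen and bromide removes the methyl group by SN2 attack, while the diaryl ether bonds and the aryl halides are inert to the reagent.

**Step 6**
Reactants: 11 3,4,5-tribromo-2-(4-bromo-2-iodophenoxy)phenol
Product: 12 1,2,3-tribromo-4-(4-bromo-2-iodophenoxy)-5-(ethenyloxy)benzene
Conditions: 2,4,6-trivinylcyclotriboroxane–pyridine complex, Cu(OAc)2, pyridine, CH2Cl2, air, rt
Reagents that add atoms: 2,4,6-trivinylcyclotriboroxane–pyridine complex, C=CB1OB(C=C)OB(C=C)O1.c1ccncc1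
Why: Chan–Lam-type oxidative C–O coupling, in which the phenoxide and a vinyl group from boron meet on copper, reductive elimination gives the aryl vinyl ether at room temperature and air returns copper to the divalent state, so the aryl iodide and bromides are not activated.

**Step 7**
Reactants: 12 1,2,3-tribromo-4-(4-bromo-2-iodophenoxy)-5-(ethenyloxy)benzene
Product: 14 1,2,3-tribromo-4-(4-bromo-2-iodophenoxy)-5-{[(Z)-2-bromoethenyl]oxy}benzene, via 1,2-dibromoethyl ether 13 (not isolated)
Conditions: Br2 (1.05 equiv), CH2Cl2, −78 °C; then DBU, −78 °C → rt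
Reagents that add atoms: bromine, BrBr
Why: Electrophilic anti-addition of Br2 to the electron-rich enol ether double bond is far faster than substitution on the deactivated rings, and the amidine base then removes HBr from the α-bromo ether by E2 elimination to give mainly the Z-bromovinyl ether, any E isomer converging in step 8.

**Step 8**
Reactants: 14 1,2,3-tribromo-4-(4-bromo-2-iodophenoxy)-5-{[(Z)-2-bromoethenyl]oxy}benzene
Product: 15 1,2,3-tribromo-4-(4-bromo-2-iodophenoxy)-5-(ethynyloxy)benzene
Conditions: KOtBu (1.5 equiv), THF, −78 → 0 °C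
Reagents that add atoms: none
Why: E2 anti-dehydrobromination, in which the hydrogen on the oxygen-bearing carbon of the Z isomer is antiperiplanar to bromine, so KOtBu should give the terminal ynol ether at low temperature without metalating or exchanging the aryl halides.

**Step 9**
Reactants: 15 1,2,3-tribromo-4-(4-bromo-2-iodophenoxy)-5-(ethynyloxy)benzene
Product: 18 2-{[3,4,5-tribromo-2-(4-bromo-2-iodophenoxy)phenoxy]ethynyl}-4,4,5,5-tetramethyl-1,3,2-dioxaborolane, via lithium acetylide 16 (not isolated), via lithium alkynylborate 17 (not isolated)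
Conditions: LiN(SiMe3)2, THF, −78 °C; i-PrOBpin, −78 °C; HCl (1.0 equiv, Et2O), −78 °C → rt
Reagents that add atoms: 2-isopropoxy-4,4,5,5-tetramethyl-1,3,2-dioxaborolane, CC(C)OB1OC(C)(C)C(C)(C)O1
Why: Deprotonation–borylation of a terminal alkyne, in which the hindered amide base, too weak to attack the aryl halides, forms the acetylide, this adds to the borate ester to give an ate complex, and one equivalent of anhydrous HCl collapses it to the alkynyl pinacolboronate.

**Step 10**
Reactants: 19 coumalic acid (2-oxo-2H-pyran-5-carboxylic acid)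
Product: 21 3,5-dibromo-2H-pyran-2-one, via 3-bromocoumalic acid 20 (not isolated)
Conditions: NBS (2.5 equiv), LiOAc, MeCN–H2O, rt
Reagents that add atoms: N-bromosuccinimide, O=C1CCC(=O)N1Br
Why: Electrophilic bromination at C3 and bromodecarboxylation at C5 (ipso attack on the carboxylate-bearing carbon with loss of CO2) by NBS should give the dibromopyrone in one flask, most likely through the 3-bromo acid.

**Step 11**
Reactants: 18 2-{[3,4,5-tribromo-2-(4-bromo-2-iodophenoxy)phenoxy]ethynyl}-4,4,5,5-tetramethyl-1,3,2-dioxaborolane; 21 3,5-dibromo-2H-pyran-2-one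
Product: 23 2-{3,5-dibromo-2-[3,4,5-tribromo-2-(4-bromo-2-iodophenoxy)phenoxy]phenyl}-4,4,5,5-tetramethyl-1,3,2-dioxaborolane, via bridged lactone 22 (not isolated)
Conditions: 21 (1.5 equiv), o-xylene, sealed tube, N2, 110 → 140 °C
Reagents that add atoms: none
Why: Proposed new method: the electron-poor diene 21 and the oxygen-activated alkyne 18 should combine in a thermal Diels–Alder reaction across C3 and C6 of the pyrone to give bridged lactone 22, which expels CO2 by retro-[4+2] and aromatises to 23; the closest known reactions are the thermal cycloaddition–decarboxylation of 2-pyrones with alkyl- and aryl-substituted alkynylboronates to arylboronates and the regioselective additions of enol ethers to 3,5-dibromo-2-pyrone. Ring A closes by this intermolecular [4+2] mode, both new C–C bonds forming in the cycloaddition and the aromatic sextet arising on loss of CO2. No stereocentre is created in 23, the two bridgehead centres of racemic 22 being erased on aromatisation. The step needs regioselectivity, with the aryloxy carbon bonding to C3 and the boron carbon to C6: oxygen lone-pair donation, reinforced by the vacant p orbital on boron, makes the boron-bearing carbon the nucleophilic terminus, and C6, vinylogous to the lactone carbonyl, is the electrophilic terminus of the diene, the pairing that enol ethers show. Chemoselectivity is secured because the halogenated aryl ether rings offer no competing diene or dienophile, and an aryl ynol ether cannot undergo the retro-ene loss of ketene that limits alkyl ynol ethers on heating.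

**Step 12**
Reactants: 23 2-{3,5-dibromo-2-[3,4,5-tribromo-2-(4-bromo-2-iodophenoxy)phenoxy]phenyl}-4,4,5,5-tetramethyl-1,3,2-dioxaborolane
Product: 25 bromoiesol B, via aryl borate ester 24 (not isolated)
Conditions: NaBO3·4H2O, THF–H2O, rt
Reagents that add atoms: sodium perborate tetrahydrate (NaBO3·4H2O), [Na+].[Na+].O[B-]1(O)OO[B-](O)(O)OO1
Why: Oxidation of the carbon–boron bond, in which peroxide adds to boron, the aryl group migrates from boron to oxygen at the same carbon and hydrolysis of the borate releases the phenol, under conditions mild enough for the aryl iodide and the diaryl ethers.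

**Compound list**
1 | guaiacol (2-methoxyphenol) | COc1ccccc1O | starting material
2 | 4-bromo-2-methoxyphenol | COc1cc(Br)ccc1O | intermediate
3 | 2,4-dibromo-6-methoxyphenol | COc1cc(Br)cc(Br)c1O | intermediate
4 | 2,3,4-tribromo-6-methoxyphenol (4,5,6-tribromoguaiacol) | COc1cc(Br)c(Br)c(Br)c1O | intermediate
5 | 4-bromo-1-fluoro-2-nitrobenzene | O=[N+]([O-])c1cc(Br)ccc1F | starting material
6 | 1,2,3-tribromo-4-(4-bromo-2-nitrophenoxy)-5-methoxybenzene | COc1cc(Br)c(Br)c(Br)c1Oc1ccc(Br)cc1[N+](=O)[O-] | intermediate
7 | 5-bromo-2-(2,3,4-tribromo-6-methoxyphenoxy)aniline | COc1cc(Br)c(Br)c(Br)c1Oc1ccc(Br)cc1N | intermediate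
8 | 5-bromo-2-(2,3,4-tribromo-6-methoxyphenoxy)benzenediazonium 4-methylbenzenesulfonate | COc1cc(Br)c(Br)c(Br)c1Oc1ccc(Br)cc1[N+]#N.Cc1ccc(S(=O)(=O)[O-])cc1 | intermediate
9 | 1,2,3-tribromo-4-(4-bromo-2-iodophenoxy)-5-methoxybenzene | COc1cc(Br)c(Br)c(Br)c1Oc1ccc(Br)cc1I | intermediate
10 | dibromo[3,4,5-tribromo-2-(4-bromo-2-iodophenoxy)phenoxy]borane | BrB(Br)Oc1cc(Br)c(Br)c(Br)c1Oc1ccc(Br)cc1I | intermediate
11 | 3,4,5-tribromo-2-(4-bromo-2-iodophenoxy)phenol | Oc1cc(Br)c(Br)c(Br)c1Oc1ccc(Br)cc1I | intermediate
12 | 1,2,3-tribromo-4-(4-bromo-2-iodophenoxy)-5-(ethenyloxy)benzene | C=COc1cc(Br)c(Br)c(Br)c1Oc1ccc(Br)cc1I | intermediate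
13 | 1,2,3-tribromo-4-(4-bromo-2-iodophenoxy)-5-(1,2-dibromoethoxy)benzene (racemic) | BrCC(Br)Oc1cc(Br)c(Br)c(Br)c1Oc1ccc(Br)cc1I | intermediate
14 | 1,2,3-tribromo-4-(4-bromo-2-iodophenoxy)-5-{[(Z)-2-bromoethenyl]oxy}benzene | Br/C=C\Oc1cc(Br)c(Br)c(Br)c1Oc1ccc(Br)cc1I | intermediate
15 | 1,2,3-tribromo-4-(4-bromo-2-iodophenoxy)-5-(ethynyloxy)benzene | C#COc1cc(Br)c(Br)c(Br)c1Oc1ccc(Br)cc1I | intermediate
16 | lithium [3,4,5-tribromo-2-(4-bromo-2-iodophenoxy)phenoxy]acetylide | [Li+].[C-]#COc1cc(Br)c(Br)c(Br)c1Oc1ccc(Br)cc1I | intermediate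
17 | lithium isopropoxy(pinacolato){[3,4,5-tribromo-2-(4-bromo-2-iodophenoxy)phenoxy]ethynyl}borate | [Li+].CC(C)O[B-]1(C#COc2cc(Br)c(Br)c(Br)c2Oc2ccc(Br)cc2I)OC(C)(C)C(C)(C)O1 | intermediate
18 | 2-{[3,4,5-tribromo-2-(4-bromo-2-iodophenoxy)phenoxy]ethynyl}-4,4,5,5-tetramethyl-1,3,2-dioxaborolane | CC1(C)OB(C#COc2cc(Br)c(Br)c(Br)c2Oc2ccc(Br)cc2I)OC1(C)C | intermediate
19 | coumalic acid (2-oxo-2H-pyran-5-carboxylic acid) | O=C(O)c1ccc(=O)oc1 | starting material
20 | 3-bromo-2-oxo-2H-pyran-5-carboxylic acid (3-bromocoumalic acid) | O=C(O)c1cc(Br)c(=O)oc1 | intermediate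
21 | 3,5-dibromo-2H-pyran-2-one | O=c1occ(Br)cc1Br | intermediate
22 | 4,7-dibromo-6-(4,4,5,5-tetramethyl-1,3,2-dioxaborolan-2-yl)-5-[3,4,5-tribromo-2-(4-bromo-2-iodophenoxy)phenoxy]-2-oxabicyclo[2.2.2]octa-5,7-dien-3-one (racemic) | O=C1OC2C(Br)=CC1(Br)C(Oc3cc(Br)c(Br)c(Br)c3Oc3ccc(Br)cc3I)=C2B4OC(C)(C)C(C)(C)O4 | intermediate
23 | 2-{3,5-dibromo-2-[3,4,5-tribromo-2-(4-bromo-2-iodophenoxy)phenoxy]phenyl}-4,4,5,5-tetramethyl-1,3,2-dioxaborolane | CC1(C)OB(c2cc(Br)cc(Br)c2Oc2cc(Br)c(Br)c(Br)c2Oc2ccc(Br)cc2I)OC1(C)C | intermediate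
24 | 2-{3,5-dibromo-2-[3,4,5-tribromo-2-(4-bromo-2-iodophenoxy)phenoxy]phenoxy}-4,4,5,5-tetramethyl-1,3,2-dioxaborolane | CC1(C)OB(Oc2cc(Br)cc(Br)c2Oc2cc(Br)c(Br)c(Br)c2Oc2ccc(Br)cc2I)OC1(C)C | intermediate
25 | bromoiesol B, 3,5-dibromo-2-[3,4,5-tribromo-2-(4-bromo-2-iodophenoxy)phenoxy]phenol | Oc1cc(Br)cc(Br)c1Oc1cc(Br)c(Br)c(Br)c1Oc1ccc(Br)cc1I | target

**Step count**
Total: 12 steps. Longest linear sequence: 11 steps (steps 1–9, 11 and 12, from guaiacol); step 10 is a one-step side branch.

**Steps most likely to fail**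

Step 11. The push–pull alkyne may oligomerise or lose boron on heating before it is intercepted by the pyrone, or the cycloaddition may proceed with the reverse orientation. The fallback uses only known reactions and leaves the cycloaddition aside. It sets out from phenol 11, which is O-arylated by SNAr with commercial 3,5-dibromo-2-fluorobenzaldehyde (K2CO3, DMF, 80 °C) to give 3,5-dibromo-2-[3,4,5-tribromo-2-(4-bromo-2-iodophenoxy)phenoxy]benzaldehyde F1. Baeyer–Villiger oxidation of the aldehyde (mCPBA, CH2Cl2, rt) gives 3,5-dibromo-2-[3,4,5-tribromo-2-(4-bromo-2-iodophenoxy)phenoxy]phenyl formate F2, and methanolysis (K2CO3, MeOH, rt) releases the phenol, so the route is rejoined at target 25.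

Step 8. The free terminal aryloxyacetylene may polymerise during isolation, or tert-butoxide may add across the electron-rich triple bond. The fallback avoids the free alkyne. It sets out from bromovinyl ether 14, which is treated with KN(SiMe3)2 (2.2 equiv, THF, −78 °C) so that elimination and metalation give potassium [3,4,5-tribromo-2-(4-bromo-2-iodophenoxy)phenoxy]acetylide F3 directly. Addition of i-PrOBpin gives potassium isopropoxy(pinacolato){[3,4,5-tribromo-2-(4-bromo-2-iodophenoxy)phenoxy]ethynyl}borate F4, and one equivalent of HCl in Et2O collapses it, so the route is rejoined at alkynylboronate 18.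

Step 6. Transfer of the hindered, electron-poor phenoxide to copper may be slow, so that conversion stalls and the vinylboron reagent is consumed by homocoupling. The fallback replaces the copper coupling by alkylation and elimination. It sets out from phenol 11, which is alkylated with a large excess of 1,2-dibromoethane (K2CO3, MeCN, reflux) to give 1,2,3-tribromo-4-(4-bromo-2-iodophenoxy)-5-(2-bromoethoxy)benzene F5. E2 elimination with KOtBu (THF, 0 °C) then gives the vinyl ether, so the route is rejoined at 12.

**Further compounds**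
F1 | step 11 | 3,5-dibromo-2-[3,4,5-tribromo-2-(4-bromo-2-iodophenoxy)phenoxy]benzaldehyde | O=Cc1cc(Br)cc(Br)c1Oc1cc(Br)c(Br)c(Br)c1Oc1ccc(Br)cc1I
F2 | step 11 | 3,5-dibromo-2-[3,4,5-tribromo-2-(4-bromo-2-iodophenoxy)phenoxy]phenyl formate | O=COc1cc(Br)cc(Br)c1Oc1cc(Br)c(Br)c(Br)c1Oc1ccc(Br)cc1I
F3 | step 8 | potassium [3,4,5-tribromo-2-(4-bromo-2-iodophenoxy)phenoxy]acetylide | [K+].[C-]#COc1cc(Br)c(Br)c(Br)c1Oc1ccc(Br)cc1I
F4 | step 8 | potassium isopropoxy(pinacolato){[3,4,5-tribromo-2-(4-bromo-2-iodophenoxy)phenoxy]ethynyl}borate | [K+].CC(C)O[B-]1(C#COc2cc(Br)c(Br)c(Br)c2Oc2ccc(Br)cc2I)OC(C)(C)C(C)(C)O1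
F5 | step 6 | 1,2,3-tribromo-4-(4-bromo-2-iodophenoxy)-5-(2-bromoethoxy)benzene | BrCCOc1cc(Br)c(Br)c(Br)c1Oc1ccc(Br)cc1I
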